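## Retrosynthetic overview

1. Target 27 (2H-chromene numbering, side chain C1' to C4') comes from the cinnamoyl chroman-5,8-quinone 25 by an internal redox isomerisation, in which the quinone oxidation level is moved into the C3=C4 double bond. 25 comes from phenol 22 by oxidative demethylation, desilylation and carbinol oxidation.
2. The strategy rests on ring A: oxygens para to each other at C5 and C8, O1 on C8a, hydrogen at C7 and the acyl arm at C6. This is the 4-alkoxyphenol pattern of a carbene/CO/alkyne benzannulation, so ring A is built de novo. C8 is the carbene carbon of 16, C8a and C4a are C6 and C5 of its dihydropyran, C5 is a CO ligand, and C6 and C7 are the alkyne carbons of 20 (new bonds C7–C8, C5–C6, C4a–C5).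
3. Carbene 16 comes from dihydropyran 12 (C6 lithiation, Cr(CO)6, O-methylation), 12 from alkynediol 10 (endo cycloisomerisation), and 10 from (R)-linalool 1. Linalool C3 becomes C2, its hydroxyl becomes O1, its vinyl group is grown into C1'–C4', and its C4, C5, C6 plus one added carbon become C3, C4, C4a, C8a.
4. Alkyne 20 comes from cinnamaldehyde 17 and HC≡CMgBr 18, followed by silylation.
5. Ring order: the pyran ring first (step 6), ring A second (step 11), the C3=C4 double bond last (step 15).

Key step: step 11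

Assumption: commercial (R)-(−)-linalool of high enantiomeric purity supplies the only stereocentre kept in 27. Its spatial arrangement is never touched, and the CIP letter changes only where substituent priorities change (2R in the chromans, 2S in 26 and 27).

Assumption: alkyne 20 is used as the racemate, so 21 to 24 are pairs of epimers at the carbinol carbon of the arm. Both epimers converge at ketone 25.

## Route

Step 1
Reactants: 1 (R)-(−)-linalool
Product: 3 (3R)-3,7-dimethyloct-6-ene-1,3-diol, via alkylborane 2 (not isolated)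
Conditions: 9-BBN (2.2 equiv), THF, 0 °C → rt; then NaOH, H2O2, 0 °C → rt
Reagents that add atoms: hydrogen peroxide, OO
Why: 9-BBN should hydroborate the monosubstituted vinyl group far faster than the trisubstituted alkene and place boron on the terminal carbon (anti-Markovnikov hydroboration–oxidation), leaving the carbinol stereocentre untouched.

Step 2
Reactants: 3 (3R)-3,7-dimethyloct-6-ene-1,3-diol
Product: 5 methyl (2E,5R)-5-hydroxy-5,9-dimethyldeca-2,8-dienoate, via hydroxy aldehyde 4 (not isolated)
Conditions: TEMPO (0.1 equiv), PhI(OAc)2 (1.1 equiv), CH2Cl2, rt; then Ph3P=CHCO2Me (1.5 equiv), rt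
Reagents that add atoms: methyl (triphenylphosphoranylidene)acetate, COC(=O)C=P(c1ccccc1)(c1ccccc1)c1ccccc1
Why: The nitroxyl-catalysed oxidation should touch only the primary alcohol, and the β-hydroxy aldehyde is trapped in the same flask by the stabilised ylide (Wittig olefination, E-selective), so that retro-aldol cleavage and dehydration of the aldehyde are avoided.

Step 3
Reactants: 5 methyl (2E,5R)-5-hydroxy-5,9-dimethyldeca-2,8-dienoate
Product: 7 methyl (2E)-4-[(2R,5RS)-5-hydroxy-2-methyloxolan-2-yl]but-2-enoate (lactol form of the hydroxy aldehyde), via secondary ozonide 6 (not isolated)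
Conditions: O3, CH2Cl2, −78 °C (Sudan Red 7B end point); then PPh3, −78 °C → rt
Reagents that add atoms: ozone, [O-][O+]=O
Why: Ozone should attack the electron-rich trisubstituted alkene much faster than the electron-poor enoate (selective ozonolysis with reductive work-up), and the freed aldehyde closes onto the tertiary hydroxyl as the five-membered lactol.

Step 4
Reactants: 7 methyl (2E)-4-[(2R,5RS)-5-hydroxy-2-methyloxolan-2-yl]but-2-enoate
Product: 8 methyl (2E,5R)-5-hydroxy-5-methylnon-2-en-8-ynoate
Conditions: MeC(O)C(N2)P(O)(OMe)2 (1.5 equiv), K2CO3 (3 equiv), MeOH, 0 °C → rt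
Reagents that add atoms: dimethyl (1-diazo-2-oxopropyl)phosphonate, CC(=O)C(=[N+]=[N-])P(=O)(OC)OC
Why: The lactol is in equilibrium with the hydroxy aldehyde, which the diazomethylphosphonate anion formed in the flask should convert into the terminal alkyne (Ohira–Bestmann variant of the Seyferth–Gilbert homologation) under conditions mild enough for the enoate.

Step 5
Reactants: 8 methyl (2E,5R)-5-hydroxy-5-methylnon-2-en-8-ynoate
Product: 10 (3E,6R)-2,6-dimethyldec-3-en-9-yne-2,6-diol, via enone 9 (not isolated)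
Conditions: MeMgBr (5 equiv), THF, −20 → 0 °C; aq NH4Cl
Reagents that add atoms: methylmagnesium bromide, C[Mg]Br
Why: Excess Grignard reagent should deprotonate the hydroxyl and the alkyne and add twice in 1,2-fashion to the ester (Grignard addition through the enone), giving the tertiary allylic alcohol with the E alkene retained.

Step 6
Reactants: 10 (3E,6R)-2,6-dimethyldec-3-en-9-yne-2,6-diol
Product: 11 (3E)-2-methyl-5-[(2R)-2-methyl-3,4-dihydro-2H-pyran-2-yl]pent-3-en-2-ol
Conditions: W(CO)6 (0.25 equiv), Et3N, THF, hν (350 nm), 60 °C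
Reagents that add atoms: none
Why: Photogenerated W(CO)5 should convert the terminal alkyne into a tungsten vinylidene that the C6 hydroxyl attacks at the terminal carbon (endo-selective alkynol cycloisomerisation), giving the six-membered enol ether, while the distal tertiary alcohol cannot reach the alkyne.

Step 7
Reactants: 11 (3E)-2-methyl-5-[(2R)-2-methyl-3,4-dihydro-2H-pyran-2-yl]pent-3-en-2-ol
Product: 12 triethyl({(3E)-2-methyl-5-[(2R)-2-methyl-3,4-dihydro-2H-pyran-2-yl]pent-3-en-2-yl}oxy)silane
Conditions: Et3SiOTf (1.3 equiv), 2,6-lutidine (2 equiv), CH2Cl2, −78 °C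
Reagents that add atoms: triethylsilyl trifluoromethanesulfonate, CC[Si](CC)(CC)OS(=O)(=O)C(F)(F)F
Why: The silyl triflate with a hindered pyridine base should silylate the remaining tertiary allylic alcohol at low temperature without protonating the enol ether (silyl ether protection).

Step 8
Reactants: 12 triethyl({(3E)-2-methyl-5-[(2R)-2-methyl-3,4-dihydro-2H-pyran-2-yl]pent-3-en-2-yl}oxy)silane; 13 chromium hexacarbonyl, Cr(CO)6
Product: 16 pentacarbonyl[methoxy{(2R)-2-methyl-2-[(2E)-4-methyl-4-(triethylsilyloxy)pent-2-en-1-yl]-3,4-dihydro-2H-pyran-6-yl}methylidene]chromium, via vinyllithium 14 (not isolated), via lithium acylchromate 15 (not isolated)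
Conditions: t-BuLi (1.2 equiv), THF, −78 → 0 °C; Cr(CO)6 (1.1 equiv), Et2O, 0 °C → rt; then Me3OBF4 (1.5 equiv), CH2Cl2, 0 °C
Reagents that add atoms: trimethyloxonium tetrafluoroborate, C[O+](C)C.F[B-](F)(F)F
Why: The enol ether C6–H is the kinetically most acidic proton for t-BuLi (α-alkoxyvinyl lithiation), the vinyllithium should add to a CO ligand of Cr(CO)6, and hard O-methylation of the acylchromate gives the carbene complex (Fischer carbene synthesis).

Step 9
Reactants: 17 (E)-cinnamaldehyde; 18 ethynylmagnesium bromide, HC≡CMgBr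
Product: 19 (1E,3RS)-1-phenylpent-1-en-4-yn-3-ol
Conditions: THF, 0 °C; aq NH4Cl
Reagents that add atoms: none
Why: The ethynyl Grignard reagent should add 1,2 to the enal (Grignard addition) to give the racemic carbinol, whose stereocentre is later erased by oxidation to the ketone.

Step 10
Reactants: 19 (1E,3RS)-1-phenylpent-1-en-4-yn-3-ol
Product: 20 tert-butyl(dimethyl){[(1E,3RS)-1-phenylpent-1-en-4-yn-3-yl]oxy}silane
Conditions: TBSCl (1.2 equiv), imidazole (2 equiv), DMF, rt
Reagents that add atoms: tert-butyldimethylsilyl chloride, CC(C)(C)[Si](C)(C)Cl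
Why: Standard silylation of a secondary alcohol should give the bulky propargylic silyl ether, which benzannulations tolerate and which raises the steric bias of the alkyne.

Step 11
Reactants: 16 pentacarbonyl[methoxy{(2R)-2-methyl-2-[(2E)-4-methyl-4-(triethylsilyloxy)pent-2-en-1-yl]-3,4-dihydro-2H-pyran-6-yl}methylidene]chromium; 20 tert-butyl(dimethyl){[(1E,3RS)-1-phenylpent-1-en-4-yn-3-yl]oxy}silane (1.5 equiv)
Product: 22 (2R)-6-[(1RS,2E)-1-{[tert-butyl(dimethyl)silyl]oxy}-3-phenylprop-2-en-1-yl]-8-methoxy-2-methyl-2-[(2E)-4-methyl-4-(triethylsilyloxy)pent-2-en-1-yl]-3,4-dihydro-2H-chromen-5-ol, via tricarbonylchromium arene complex 21 (not isolated)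
Conditions: THF (0.05 M), 50 °C, Ar; then air, rt; Et3N-buffered silica
Reagents that add atoms: none
Why: Warming should expel one cis CO from 16, the terminal alkyne then inserts into the Cr=C bond with its CH terminus bonding to the carbene carbon (C7–C8), CO inserts at the new carbene carbon to give a chromium-bound vinylketene (C5–C6), and this dienylketene closes onto C5 of the dihydropyran (C4a–C5) before the cyclohexadienone enolises to the chromium-bound phenol 21, which air decomplexes. The closest known reaction type is the Dötz benzannulation of dihydropyranyl and other cycloalkenyl alkoxycarbene chromium complexes with terminal alkynes to 4-methoxyphenols. Ring A is closed by a thermal 6π-electrocyclisation of the metal-bound dienylketene followed by tautomerisation. No stereocentre is created, since C2 is remote and untouched and the silyloxy-bearing carbon enters as the racemate. The step needs the regiochemistry that puts the silyloxyallyl group next to the new C5 hydroxyl and hydrogen at C7, and this is secured by the terminal alkyne, because the substituent on the alkyne carbon that bonds to the former carbene carbon clashes with a CO ligand in the vinylcarbene intermediate, so that carbon carries hydrogen. The step also needs the alkyne to outcompete the two alkenes for chromium, which the excess of alkyne and the THF medium (which favours phenol formation from alkenylcarbenes) should provide.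

Step 12
Reactants: 22 (2R)-6-[(1RS,2E)-1-{[tert-butyl(dimethyl)silyl]oxy}-3-phenylprop-2-en-1-yl]-8-methoxy-2-methyl-2-[(2E)-4-methyl-4-(triethylsilyloxy)pent-2-en-1-yl]-3,4-dihydro-2H-chromen-5-ol
Product: 23 (2R)-6-[(1RS,2E)-1-{[tert-butyl(dimethyl)silyl]oxy}-3-phenylprop-2-en-1-yl]-2-methyl-2-[(2E)-4-methyl-4-(triethylsilyloxy)pent-2-en-1-yl]-3,4-dihydro-2H-chromene-5,8-dione
Conditions: (NH4)2Ce(NO3)6 (2.5 equiv), MeCN/H2O, 0 °C, 10 min
Reagents that add atoms: water, O
Why: Two-electron oxidation of the 4-methoxyphenol, with water adding at C8 and methanol leaving, should give the para-quinone within minutes (oxidative demethylation), faster than any reaction at the alkenes or the silyl ethers.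

Step 13
Reactants: 23 (2R)-6-[(1RS,2E)-1-{[tert-butyl(dimethyl)silyl]oxy}-3-phenylprop-2-en-1-yl]-2-methyl-2-[(2E)-4-methyl-4-(triethylsilyloxy)pent-2-en-1-yl]-3,4-dihydro-2H-chromene-5,8-dione
Product: 24 (2R)-6-[(1RS,2E)-1-hydroxy-3-phenylprop-2-en-1-yl]-2-[(2E)-4-hydroxy-4-methylpent-2-en-1-yl]-2-methyl-3,4-dihydro-2H-chromene-5,8-dione
Conditions: HF·pyridine, pyridine, THF, 0 °C → rt
Reagents that add atoms: none
Why: Buffered HF·pyridine should cleave both silyl ethers (fluoride desilylation), and the electron-poor quinone disfavours ionisation of the freed allylic carbinol, which would be a danger next to an electron-rich phenol.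

Step 14
Reactants: 24 (2R)-6-[(1RS,2E)-1-hydroxy-3-phenylprop-2-en-1-yl]-2-[(2E)-4-hydroxy-4-methylpent-2-en-1-yl]-2-methyl-3,4-dihydro-2H-chromene-5,8-dione
Product: 25 (2R)-2-[(2E)-4-hydroxy-4-methylpent-2-en-1-yl]-2-methyl-6-[(2E)-3-phenylprop-2-enoyl]-3,4-dihydro-2H-chromene-5,8-dione
Conditions: activated MnO2 (20 equiv), CH2Cl2, rt; filter through Celite; solution used at once
Reagents that add atoms: none
Why: Activated MnO2 should oxidise the allylic secondary alcohol selectively (allylic alcohol oxidation) under neutral anhydrous conditions, leaving the tertiary alcohol and the quinone alone and making both carbinol epimers converge on one ketone.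

Step 15
Reactants: 25 (2R)-2-[(2E)-4-hydroxy-4-methylpent-2-en-1-yl]-2-methyl-6-[(2E)-3-phenylprop-2-enoyl]-3,4-dihydro-2H-chromene-5,8-dione
Product: 27 (2E)-1-{(2S)-5,8-dihydroxy-2-[(2E)-4-hydroxy-4-methylpent-2-en-1-yl]-2-methyl-2H-chromen-6-yl}-3-phenylprop-2-en-1-one (CNP0327890.1), via ortho-quinone methide 26 (not isolated)
Conditions: DABCO (0.2 equiv), degassed PhMe (0.01 M), rt, Ar, dark; then pH 5 buffer
Reagents that add atoms: none
Why: Proposed new method: the amine should remove a C4 proton, which is vinylogous to the C8 carbonyl through C4a=C8a, to give ortho-quinone methide 26, and a second proton transfer from C3 (vinylogous to the C5 carbonyl through C4=C4a) to O5 aromatises ring A, so the quinone is reduced to the hydroquinone while C3–C4 is dehydrogenated without external oxidant, driven by aromatisation and the chelated C5 hydroxyl and leaving C2 untouched; the closest known reaction types are the amine-promoted tautomerisation of alkyl- and prenylquinones to ortho-quinone methides (chromenol formation) and the tautomerisation of ortho-quinone methides that carry β-hydrogens to ortho-vinylphenols.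

## Compound list

1 | (R)-(−)-linalool, (3R)-3,7-dimethylocta-1,6-dien-3-ol | CC(C)=CCC[C@](C)(C=C)O | starting material
2 | 9-[(3S)-3-hydroxy-3,7-dimethyloct-6-en-1-yl]-9-borabicyclo[3.3.1]nonane (alkylborane formed in the flask; same spatial arrangement as 1, letter changed by priority only) | CC(C)=CCC[C@](C)(CCB1C2CCCC1CCC2)O | intermediate
3 | (3R)-3,7-dimethyloct-6-ene-1,3-diol | CC(C)=CCC[C@](C)(CCO)O | intermediate
4 | (3R)-3-hydroxy-3,7-dimethyloct-6-enal (formed in the flask) | CC(C)=CCC[C@](C)(CC=O)O | intermediate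
5 | methyl (2E,5R)-5-hydroxy-5,9-dimethyldeca-2,8-dienoate | CC(C)=CCC[C@](C)(C/C=C/C(=O)OC)O | intermediate
6 | methyl (2E,5R)-7-(5,5-dimethyl-1,2,4-trioxolan-3-yl)-5-hydroxy-5-methylhept-2-enoate (secondary ozonide formed in the flask) | CC1(C)OOC(CC[C@](C)(C/C=C/C(=O)OC)O)O1 | intermediate
7 | methyl (2E)-4-[(2R,5RS)-5-hydroxy-2-methyloxolan-2-yl]but-2-enoate | OC1CC[C@](C)(C/C=C/C(=O)OC)O1 | intermediate
8 | methyl (2E,5R)-5-hydroxy-5-methylnon-2-en-8-ynoate | C#CCC[C@](C)(C/C=C/C(=O)OC)O | intermediate
9 | (3E,6R)-6-hydroxy-6-methyldec-3-en-9-yn-2-one (formed in the flask) | C#CCC[C@](C)(C/C=C/C(C)=O)O | intermediate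
10 | (3E,6R)-2,6-dimethyldec-3-en-9-yne-2,6-diol | C#CCC[C@](C)(C/C=C/C(C)(C)O)O | intermediate
11 | (3E)-2-methyl-5-[(2R)-2-methyl-3,4-dihydro-2H-pyran-2-yl]pent-3-en-2-ol | C1=CCC[C@](C)(C/C=C/C(C)(C)O)O1 | intermediate
12 | triethyl({(3E)-2-methyl-5-[(2R)-2-methyl-3,4-dihydro-2H-pyran-2-yl]pent-3-en-2-yl}oxy)silane | C1=CCC[C@](C)(C/C=C/C(C)(C)O[Si](CC)(CC)CC)O1 | intermediate
13 | chromium hexacarbonyl, Cr(CO)6 | O=C=[Cr](=C=O)(=C=O)(=C=O)(=C=O)=C=O | starting material
14 | {(2R)-2-methyl-2-[(2E)-4-methyl-4-(triethylsilyloxy)pent-2-en-1-yl]-3,4-dihydro-2H-pyran-6-yl}lithium (formed in the flask) | [Li]C1=CCC[C@](C)(C/C=C/C(C)(C)O[Si](CC)(CC)CC)O1 | intermediate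
15 | lithium pentacarbonyl({(2R)-2-methyl-2-[(2E)-4-methyl-4-(triethylsilyloxy)pent-2-en-1-yl]-3,4-dihydro-2H-pyran-6-yl}carbonyl)chromate (formed in the flask) | [Li+].[O-]C(=[Cr](=C=O)(=C=O)(=C=O)(=C=O)=C=O)C1=CCC[C@](C)(C/C=C/C(C)(C)O[Si](CC)(CC)CC)O1 | intermediate
16 | pentacarbonyl[methoxy{(2R)-2-methyl-2-[(2E)-4-methyl-4-(triethylsilyloxy)pent-2-en-1-yl]-3,4-dihydro-2H-pyran-6-yl}methylidene]chromium | COC(=[Cr](=C=O)(=C=O)(=C=O)(=C=O)=C=O)C1=CCC[C@](C)(C/C=C/C(C)(C)O[Si](CC)(CC)CC)O1 | intermediate
17 | (E)-cinnamaldehyde | O=C/C=C/c1ccccc1 | starting material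
18 | ethynylmagnesium bromide, HC≡CMgBr | C#C[Mg]Br | starting material
19 | (1E,3RS)-1-phenylpent-1-en-4-yn-3-ol | C#CC(O)/C=C/c1ccccc1 | intermediate
20 | tert-butyl(dimethyl){[(1E,3RS)-1-phenylpent-1-en-4-yn-3-yl]oxy}silane | C#CC(O[Si](C)(C)C(C)(C)C)/C=C/c1ccccc1 | intermediate
21 | tricarbonyl(η6-arene)chromium complex of phenol 22, Cr(CO)3 bound to ring A (formed in the flask) | CC[Si](CC)(CC)OC(C)(C)/C=C/C[C@@]1(C)CCc2c(O)c(C(O[Si](C)(C)C(C)(C)C)/C=C/c3ccccc3)cc(OC)c2O1.O=C=[Cr](=C=O)=C=O | intermediate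
22 | (2R)-6-[(1RS,2E)-1-{[tert-butyl(dimethyl)silyl]oxy}-3-phenylprop-2-en-1-yl]-8-methoxy-2-methyl-2-[(2E)-4-methyl-4-(triethylsilyloxy)pent-2-en-1-yl]-3,4-dihydro-2H-chromen-5-ol | CC[Si](CC)(CC)OC(C)(C)/C=C/C[C@@]1(C)CCc2c(O)c(C(O[Si](C)(C)C(C)(C)C)/C=C/c3ccccc3)cc(OC)c2O1 | intermediate
23 | (2R)-6-[(1RS,2E)-1-{[tert-butyl(dimethyl)silyl]oxy}-3-phenylprop-2-en-1-yl]-2-methyl-2-[(2E)-4-methyl-4-(triethylsilyloxy)pent-2-en-1-yl]-3,4-dihydro-2H-chromene-5,8-dione | CC[Si](CC)(CC)OC(C)(C)/C=C/C[C@@]1(C)CCC2=C(O1)C(=O)C=C(C(O[Si](C)(C)C(C)(C)C)/C=C/c3ccccc3)C2=O | intermediate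
24 | (2R)-6-[(1RS,2E)-1-hydroxy-3-phenylprop-2-en-1-yl]-2-[(2E)-4-hydroxy-4-methylpent-2-en-1-yl]-2-methyl-3,4-dihydro-2H-chromene-5,8-dione | CC(C)(O)/C=C/C[C@@]1(C)CCC2=C(O1)C(=O)C=C(C(O)/C=C/c3ccccc3)C2=O | intermediate
25 | (2R)-2-[(2E)-4-hydroxy-4-methylpent-2-en-1-yl]-2-methyl-6-[(2E)-3-phenylprop-2-enoyl]-3,4-dihydro-2H-chromene-5,8-dione | CC(C)(O)/C=C/C[C@@]1(C)CCC2=C(O1)C(=O)C=C(C(=O)/C=C/c3ccccc3)C2=O | intermediate
26 | (2S)-8-hydroxy-2-[(2E)-4-hydroxy-4-methylpent-2-en-1-yl]-2-methyl-6-[(2E)-3-phenylprop-2-enoyl]-2,3-dihydro-5H-chromen-5-one (ortho-quinone methide formed in the flask; same spatial arrangement at C2) | CC(C)(O)/C=C/C[C@@]1(C)CC=C2C(=O)C(C(=O)/C=C/c3ccccc3)=CC(O)=C2O1 | intermediate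
27 | (2E)-1-{(2S)-5,8-dihydroxy-2-[(2E)-4-hydroxy-4-methylpent-2-en-1-yl]-2-methyl-2H-chromen-6-yl}-3-phenylprop-2-en-1-one (CNP0327890.1) | CC(C)(O)/C=C/C[C@@]1(C)C=Cc2c(O)c(C(=O)/C=C/c3ccccc3)cc(O)c2O1 | target

## Step count and risks

Total step count: 15. Longest linear sequence: 13 steps (steps 1 to 8, then 11 to 15). Steps 9 and 10 are the two-step alkyne branch.

**Step 15 (bears the label "Proposed new method:").** The ortho-quinone methide may dimerise or be captured by the amine. The amine may be oxidised by the electron-poor quinone. Base may close the 2'-hydroxychalcone to a flavanone, and the second proton shift from C3 may be slow. The fallback uses only known reactions; it sets out from 25 and comes back at 27. Reduction of 25 with Na2S2O4 in THF/H2O should give the chroman hydroquinone F1. TBSCl and imidazole in DMF at 0 °C should silylate only the C8 hydroxyl, since the C5 hydroxyl is chelated to the ketone, to give the 8-O-silyl chroman F2. DDQ in benzene at reflux should then dehydrogenate C3–C4 by hydride abstraction at C4 and loss of a C3 proton, the established conversion of oxygenated chromans with a chelated ortho-acyl phenol into 2H-chromenes, to give the 8-O-silyl chromene F3. Bu4NF buffered with AcOH in THF at 0 °C should release 27. Light is kept out throughout so that the 2H-chromene does not ring-open and lose its configuration.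

**Step 11 (key step).** Once the ortho hydroxyl is in place, the silyloxy-bearing carbon may ionise (loss of silanol, ortho-quinone methide formation and closure to a flavene). The skipped enyne may also divert the vinylcarbene intermediate (uptake of a second alkyne or cyclisation onto an alkene), so that little phenol is formed. The fallback keeps the benzannulation but builds the arm afterwards; it sets out from 16 and comes back at 24. Carbene 16 and commercial 3,3-diethoxyprop-1-yne under the conditions of step 11 should give the acetal phenol F4, and PPTS in wet acetone should unmask the salicylaldehyde F5. (E)-PhCH=CHLi (from (E)-β-bromostyrene and t-BuLi at −78 °C, 2.5 equiv) in THF should add to the aldehyde to give the carbinol phenol F6. (NH4)2Ce(NO3)6 in MeCN/H2O at 0 °C should give the quinone carbinol F7, and HF·pyridine should remove the triethylsilyl group to give 24.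

**Step 14.** The electron-poor cinnamoyl quinone may be lost on the oxide surface or during handling by hydration, conjugate addition or oligomerisation. The fallback moves the carbinol oxidation to the phenol stage, where the product is a stable chelated 2'-hydroxychalcone; it sets out from 22 and comes back at 25. Bu4NF buffered with AcOH in THF should remove both silyl groups to give the triol F8, which is handled under neutral conditions. MnO2 in CH2Cl2 should oxidise the ortho-hydroxybenzylic allylic alcohol to the chalcone F9. (NH4)2Ce(NO3)6 in MeCN/H2O at 0 °C should then give 25, which is extracted, dried and carried in solution directly into step 15.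

Further compounds

F1 | step 15 | (2E)-1-{(2R)-5,8-dihydroxy-2-[(2E)-4-hydroxy-4-methylpent-2-en-1-yl]-2-methyl-3,4-dihydro-2H-chromen-6-yl}-3-phenylprop-2-en-1-one | CC(C)(O)/C=C/C[C@@]1(C)CCc2c(O)c(C(=O)/C=C/c3ccccc3)cc(O)c2O1
F2 | step 15 | (2E)-1-{(2R)-8-{[tert-butyl(dimethyl)silyl]oxy}-5-hydroxy-2-[(2E)-4-hydroxy-4-methylpent-2-en-1-yl]-2-methyl-3,4-dihydro-2H-chromen-6-yl}-3-phenylprop-2-en-1-one | CC(C)(O)/C=C/C[C@@]1(C)CCc2c(O)c(C(=O)/C=C/c3ccccc3)cc(O[Si](C)(C)C(C)(C)C)c2O1
F3 | step 15 | (2E)-1-{(2S)-8-{[tert-butyl(dimethyl)silyl]oxy}-5-hydroxy-2-[(2E)-4-hydroxy-4-methylpent-2-en-1-yl]-2-methyl-2H-chromen-6-yl}-3-phenylprop-2-en-1-one | CC(C)(O)/C=C/C[C@@]1(C)C=Cc2c(O)c(C(=O)/C=C/c3ccccc3)cc(O[Si](C)(C)C(C)(C)C)c2O1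
F4 | step 11 | (2R)-6-(diethoxymethyl)-8-methoxy-2-methyl-2-[(2E)-4-methyl-4-(triethylsilyloxy)pent-2-en-1-yl]-3,4-dihydro-2H-chromen-5-ol | CC[Si](CC)(CC)OC(C)(C)/C=C/C[C@@]1(C)CCc2c(O)c(C(OCC)OCC)cc(OC)c2O1
F5 | step 11 | (2R)-5-hydroxy-8-methoxy-2-methyl-2-[(2E)-4-methyl-4-(triethylsilyloxy)pent-2-en-1-yl]-3,4-dihydro-2H-chromene-6-carbaldehyde | CC[Si](CC)(CC)OC(C)(C)/C=C/C[C@@]1(C)CCc2c(O)c(C=O)cc(OC)c2O1
F6 | step 11 | (2R)-6-[(1RS,2E)-1-hydroxy-3-phenylprop-2-en-1-yl]-8-methoxy-2-methyl-2-[(2E)-4-methyl-4-(triethylsilyloxy)pent-2-en-1-yl]-3,4-dihydro-2H-chromen-5-ol | CC[Si](CC)(CC)OC(C)(C)/C=C/C[C@@]1(C)CCc2c(O)c(C(O)/C=C/c3ccccc3)cc(OC)c2O1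
F7 | step 11 | (2R)-6-[(1RS,2E)-1-hydroxy-3-phenylprop-2-en-1-yl]-2-methyl-2-[(2E)-4-methyl-4-(triethylsilyloxy)pent-2-en-1-yl]-3,4-dihydro-2H-chromene-5,8-dione | CC[Si](CC)(CC)OC(C)(C)/C=C/C[C@@]1(C)CCC2=C(O1)C(=O)C=C(C(O)/C=C/c3ccccc3)C2=O
F8 | step 14 | (2R)-6-[(1RS,2E)-1-hydroxy-3-phenylprop-2-en-1-yl]-2-[(2E)-4-hydroxy-4-methylpent-2-en-1-yl]-8-methoxy-2-methyl-3,4-dihydro-2H-chromen-5-ol | CC(C)(O)/C=C/C[C@@]1(C)CCc2c(O)c(C(O)/C=C/c3ccccc3)cc(OC)c2O1
F9 | step 14 | (2E)-1-{(2R)-5-hydroxy-2-[(2E)-4-hydroxy-4-methylpent-2-en-1-yl]-8-methoxy-2-methyl-3,4-dihydro-2H-chromen-6-yl}-3-phenylprop-2-en-1-one | CC(C)(O)/C=C/C[C@@]1(C)CCc2c(O)c(C(=O)/C=C/c3ccccc3)cc(OC)c2O1
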